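**Plan**

- Retrosynthesis: the four benzyl ethers are cut last. Ring C of the acacetin half is then cut at C3–C4 and O1–C2 into a salicylaldehyde and an anisoyl sulfoxonium ylide. Behind that, the formyl C–C bond, the apigenin ring C (O1–C2 and the chalcone Cα–Cβ bond) and the diaryl ether C–O bond are cut.
- Enabling feature: in ring A of the acacetin half, C8a (the carbon that carries O1) lies between C8 (aryloxy) and C4a. A hydroxyl left free only there sits next to a formyl group on C4a, steers rhodium into the formyl C–H bond and afterwards becomes O1.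
- Forward, first part: 2,4,6-trihydroxybenzaldehyde is capped (two benzyl, one MOM), oxidised to a phenol and joined to 4-fluorobenzaldehyde as a diaryl ether. The apigenin ring C then arises from a chalcone.
- Forward, second part: MOM removal and ortho-formylation unveil the salicylaldehyde, the acacetin ring C arises last in the rhodium annulation, and hydrogenolysis frees the four hydroxyls.
- Stereochemistry: the target has no stereocentre. The only stereo-element on the way is the E alkene of the chalcone, which is consumed on cyclisation.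

Key step: step 11

Remark: atom labels follow flavone numbering (O1, C2, C3, C4, C4a, C5 to C8, C8a); ring A is the benzo ring and ring C the pyranone ring; Bn = benzyl, MOM = methoxymethyl.

**Route**

Step 1
Reactants: 1 2,4,6-trihydroxybenzaldehyde
Product: 2 2,4-bis(benzyloxy)-6-hydroxybenzaldehyde
Conditions: BnBr (2.1 equiv), K2CO3, DMF, 0 °C to rt
Reagents that add atoms: benzyl bromide, BrCc1ccccc1
Why: Williamson O-benzylation takes the para hydroxyl and one ortho hydroxyl, while the second ortho hydroxyl is held back by its hydrogen bond to the formyl oxygen.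

Step 2
Reactants: 2 2,4-bis(benzyloxy)-6-hydroxybenzaldehyde
Product: 3 2,4-bis(benzyloxy)-6-(methoxymethoxy)benzaldehyde
Conditions: NaH, MOMCl, DMF, 0 °C to rt
Reagents that add atoms: chloromethyl methyl ether, COCCl
Why: O-alkylation of the sodium phenoxide (Williamson type) breaks the chelate and caps the last hydroxyl as an acid-labile acetal that is orthogonal to the benzyl ethers.

Step 3
Reactants: 3 2,4-bis(benzyloxy)-6-(methoxymethoxy)benzaldehyde
Product: 5 2,4-bis(benzyloxy)-6-(methoxymethoxy)phenol, via aryl formate 4 (not isolated)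
Conditions: mCPBA, CH2Cl2, 0 °C to rt; then KOH, MeOH/H2O, 0 °C, N2
Reagents that add atoms: 3-chloroperoxybenzoic acid (mCPBA), O=C(OO)c1cccc(Cl)c1
Why: Baeyer–Villiger (Dakin-type) oxidation, in which the electron-rich trialkoxyaryl group migrates to give formate 4, whose saponification leaves the MOM and benzyl ethers untouched; the air-sensitive phenol is used at once.

Step 4
Reactants: 5 2,4-bis(benzyloxy)-6-(methoxymethoxy)phenol; 6 4-fluorobenzaldehyde
Product: 7 4-[2,4-bis(benzyloxy)-6-(methoxymethoxy)phenoxy]benzaldehyde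
Conditions: K2CO3, DMF, 110 °C, N2
Reagents that add atoms: none
Why: Nucleophilic aromatic substitution by addition–elimination, in which the para formyl group stabilises the Meisenheimer intermediate so that even the doubly ortho-substituted phenoxide displaces fluoride.

Step 5
Reactants: 8 2,4,6-trihydroxyacetophenone
Product: 9 1-[2,4-bis(benzyloxy)-6-hydroxyphenyl]ethan-1-one
Conditions: BnBr (2.1 equiv), K2CO3, DMF, rt to 60 °C
Reagents that add atoms: benzyl bromide, BrCc1ccccc1
Why: Williamson O-benzylation that stops at the dibenzyl ether because the remaining ortho hydroxyl is chelated to the acetyl oxygen.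

Step 6
Reactants: 7 4-[2,4-bis(benzyloxy)-6-(methoxymethoxy)phenoxy]benzaldehyde; 9 1-[2,4-bis(benzyloxy)-6-hydroxyphenyl]ethan-1-one
Product: 10 (E)-1-[2,4-bis(benzyloxy)-6-hydroxyphenyl]-3-{4-[2,4-bis(benzyloxy)-6-(methoxymethoxy)phenoxy]phenyl}prop-2-en-1-one
Conditions: KOH (50% aq.), EtOH/THF, rt; AcOH quench
Reagents that add atoms: none
Why: Claisen–Schmidt condensation of the methyl ketone enolate with the non-enolisable aldehyde, whose dehydration gives the conjugated E enone as the thermodynamic isomer.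

Step 7
Reactants: 10 (E)-1-[2,4-bis(benzyloxy)-6-hydroxyphenyl]-3-{4-[2,4-bis(benzyloxy)-6-(methoxymethoxy)phenoxy]phenyl}prop-2-en-1-one
Product: 11 5,7-bis(benzyloxy)-2-{4-[2,4-bis(benzyloxy)-6-(methoxymethoxy)phenoxy]phenyl}-4H-chromen-4-one
Conditions: I2 (10 mol%), DMSO, 130 °C; aq. Na2S2O3 work-up
Reagents that add atoms: none
Why: Iodine-catalysed oxidative cyclisation of a 2'-hydroxychalcone (6-endo oxa-Michael closure, α-iodination and loss of HI, with DMSO turning HI back into I2), kept to a low iodine loading so that the MOM acetal should largely survive; any material that loses it would converge in step 8.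

Step 8
Reactants: 11 5,7-bis(benzyloxy)-2-{4-[2,4-bis(benzyloxy)-6-(methoxymethoxy)phenoxy]phenyl}-4H-chromen-4-one
Product: 12 5,7-bis(benzyloxy)-2-{4-[2,4-bis(benzyloxy)-6-hydroxyphenoxy]phenyl}-4H-chromen-4-one
Conditions: conc. HCl (cat.), MeOH/THF, 50 °C
Reagents that add atoms: none
Why: Acid-catalysed acetal methanolysis removes the MOM group, while benzyl ethers, diaryl ether and flavone are inert to dilute acid.

Step 9
Reactants: 12 5,7-bis(benzyloxy)-2-{4-[2,4-bis(benzyloxy)-6-hydroxyphenoxy]phenyl}-4H-chromen-4-one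
Product: 14 4,6-bis(benzyloxy)-3-{4-[5,7-bis(benzyloxy)-4-oxo-4H-chromen-2-yl]phenoxy}-2-hydroxybenzaldehyde, via salicyl alcohol 13 (not isolated)
Conditions: MgCl2 (anhydrous), Et3N, (CH2O)n, THF, reflux; aq. HCl work-up
Reagents that add atoms: paraformaldehyde (as formaldehyde), C=O
Why: Magnesium-mediated ortho-formylation (Casnati–Skattebøl reaction), in which the magnesium phenoxide delivers formaldehyde through a six-membered chelate to the only free ortho carbon and the magnesium alkoxide of 13 passes hydride to a second formaldehyde (Oppenauer-type), so the free para carbon is not addressed.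

Step 10
Reactants: 15 4-methoxybenzoyl chloride
Product: 16 dimethylsulfoxonium 2-(4-methoxyphenyl)-2-oxoethylide
Conditions: Me3S(O)I (3 equiv), KOtBu (3 equiv), THF, reflux; then 15, 0 °C to rt
Reagents that add atoms: trimethylsulfoxonium iodide, C[S+](C)(C)=O.[I-]
Why: C-acylation of dimethylsulfoxonium methylide (the Corey–Chaykovsky reagent) by the acid chloride, after which a second equivalent of methylide deprotonates the acylsulfoxonium salt to the stabilised β-keto ylide.

Step 11
Reactants: 14 4,6-bis(benzyloxy)-3-{4-[5,7-bis(benzyloxy)-4-oxo-4H-chromen-2-yl]phenoxy}-2-hydroxybenzaldehyde; 16 dimethylsulfoxonium 2-(4-methoxyphenyl)-2-oxoethylide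
Product: 18 5,7-bis(benzyloxy)-8-{4-[5,7-bis(benzyloxy)-4-oxo-4H-chromen-2-yl]phenoxy}-2-(4-methoxyphenyl)-4H-chromen-4-one, via 1,3-diketone 17 (not isolated)
Conditions: [RhCl2(C5Me5)]2 (4 mol%), AgSbF6 (16 mol%), PivOH (0.5 equiv), 16 (1.5 equiv), ClCH2CH2Cl, 100 °C, Ar
Reagents that add atoms: none
Why: Cationic trivalent rhodium from [RhCl2(C5Me5)]2 and AgSbF6 binds the phenoxide of 14 and cleaves the adjacent formyl C–H bond by concerted metalation–deprotonation to a five-membered acyl rhodacycle; ylide 16 coordinates, loses dimethyl sulfoxide to a rhodium carbene, and acyl migration to the carbene carbon followed by protonation forms C3–C4 and releases diketone 17. The closest known reaction type is the redox-neutral [RhCl2(C5Me5)]2-catalysed annulation of salicylaldehydes with sulfoxonium ylides or diazo ketones to chromones and flavones. Ring C closes when the phenol of 17 adds to the anisyl ketone (6-exo-trig) and the hemiketal loses water under the acidic conditions, which forms O1–C2. No stereocentre is created. The step needs formyl rather than aryl C–H cleavage and closure through the oxygen next to C8: the only free hydroxyl of 14 lies between the formyl carbon and the aryloxy carbon, all other oxygens are benzyl ethers, and the peri position of the existing chromone carbonyl is blocked by a benzyloxy group, so no competing chelate can form.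

Step 12
Reactants: 18 5,7-bis(benzyloxy)-8-{4-[5,7-bis(benzyloxy)-4-oxo-4H-chromen-2-yl]phenoxy}-2-(4-methoxyphenyl)-4H-chromen-4-one
Product: 19 5,7-dihydroxy-8-[4-(5,7-dihydroxy-4-oxo-4H-chromen-2-yl)phenoxy]-2-(4-methoxyphenyl)-4H-chromen-4-one
Conditions: H2 (1 atm), 10% Pd/C, THF/MeOH, rt
Reagents that add atoms: none
Why: Catalytic hydrogenolysis cleaves the four benzylic C–O bonds, while the chromone C2–C3 double bonds, the diaryl ether and the methyl ether are expected to be inert at ambient pressure.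

**Compound list**

1 | 2,4,6-trihydroxybenzaldehyde | O=Cc1c(O)cc(O)cc1O | starting material
2 | 2,4-bis(benzyloxy)-6-hydroxybenzaldehyde | O=Cc1c(O)cc(OCc2ccccc2)cc1OCc1ccccc1 | intermediate
3 | 2,4-bis(benzyloxy)-6-(methoxymethoxy)benzaldehyde | COCOc1cc(OCc2ccccc2)cc(OCc2ccccc2)c1C=O | intermediate
4 | 2,4-bis(benzyloxy)-6-(methoxymethoxy)phenyl formate | COCOc1cc(OCc2ccccc2)cc(OCc2ccccc2)c1OC=O | intermediate
5 | 2,4-bis(benzyloxy)-6-(methoxymethoxy)phenol | COCOc1cc(OCc2ccccc2)cc(OCc2ccccc2)c1O | intermediate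
6 | 4-fluorobenzaldehyde | O=Cc1ccc(F)cc1 | starting material
7 | 4-[2,4-bis(benzyloxy)-6-(methoxymethoxy)phenoxy]benzaldehyde | COCOc1cc(OCc2ccccc2)cc(OCc2ccccc2)c1Oc1ccc(C=O)cc1 | intermediate
8 | 2,4,6-trihydroxyacetophenone | CC(=O)c1c(O)cc(O)cc1O | starting material
9 | 1-[2,4-bis(benzyloxy)-6-hydroxyphenyl]ethan-1-one | CC(=O)c1c(O)cc(OCc2ccccc2)cc1OCc1ccccc1 | intermediate
10 | (E)-1-[2,4-bis(benzyloxy)-6-hydroxyphenyl]-3-{4-[2,4-bis(benzyloxy)-6-(methoxymethoxy)phenoxy]phenyl}prop-2-en-1-one | COCOc1cc(OCc2ccccc2)cc(OCc2ccccc2)c1Oc1ccc(/C=C/C(=O)c2c(O)cc(OCc3ccccc3)cc2OCc2ccccc2)cc1 | intermediate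
11 | 5,7-bis(benzyloxy)-2-{4-[2,4-bis(benzyloxy)-6-(methoxymethoxy)phenoxy]phenyl}-4H-chromen-4-one | COCOc1cc(OCc2ccccc2)cc(OCc2ccccc2)c1Oc1ccc(-c2cc(=O)c3c(OCc4ccccc4)cc(OCc4ccccc4)cc3o2)cc1 | intermediate
12 | 5,7-bis(benzyloxy)-2-{4-[2,4-bis(benzyloxy)-6-hydroxyphenoxy]phenyl}-4H-chromen-4-one | Oc1cc(OCc2ccccc2)cc(OCc2ccccc2)c1Oc1ccc(-c2cc(=O)c3c(OCc4ccccc4)cc(OCc4ccccc4)cc3o2)cc1 | intermediate
13 | 5,7-bis(benzyloxy)-2-{4-[4,6-bis(benzyloxy)-2-hydroxy-3-(hydroxymethyl)phenoxy]phenyl}-4H-chromen-4-one (present in the flask as its magnesium alkoxide) | OCc1c(O)c(Oc2ccc(-c3cc(=O)c4c(OCc5ccccc5)cc(OCc5ccccc5)cc4o3)cc2)c(OCc2ccccc2)cc1OCc1ccccc1 | intermediate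
14 | 4,6-bis(benzyloxy)-3-{4-[5,7-bis(benzyloxy)-4-oxo-4H-chromen-2-yl]phenoxy}-2-hydroxybenzaldehyde | O=Cc1c(O)c(Oc2ccc(-c3cc(=O)c4c(OCc5ccccc5)cc(OCc5ccccc5)cc4o3)cc2)c(OCc2ccccc2)cc1OCc1ccccc1 | intermediate
15 | 4-methoxybenzoyl chloride | COc1ccc(C(Cl)=O)cc1 | starting material
16 | dimethylsulfoxonium 2-(4-methoxyphenyl)-2-oxoethylide | COc1ccc(C(=O)C=S(C)(C)=O)cc1 | intermediate
17 | 1-[4,6-bis(benzyloxy)-3-{4-[5,7-bis(benzyloxy)-4-oxo-4H-chromen-2-yl]phenoxy}-2-hydroxyphenyl]-3-(4-methoxyphenyl)propane-1,3-dione | COc1ccc(C(=O)CC(=O)c2c(O)c(Oc3ccc(-c4cc(=O)c5c(OCc6ccccc6)cc(OCc6ccccc6)cc5o4)cc3)c(OCc3ccccc3)cc2OCc2ccccc2)cc1 | intermediate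
18 | 5,7-bis(benzyloxy)-8-{4-[5,7-bis(benzyloxy)-4-oxo-4H-chromen-2-yl]phenoxy}-2-(4-methoxyphenyl)-4H-chromen-4-one | COc1ccc(-c2cc(=O)c3c(OCc4ccccc4)cc(OCc4ccccc4)c(Oc4ccc(-c5cc(=O)c6c(OCc7ccccc7)cc(OCc7ccccc7)cc6o5)cc4)c3o2)cc1 | intermediate
19 | 5,7-dihydroxy-8-[4-(5,7-dihydroxy-4-oxo-4H-chromen-2-yl)phenoxy]-2-(4-methoxyphenyl)-4H-chromen-4-one | COc1ccc(-c2cc(=O)c3c(O)cc(O)c(Oc4ccc(-c5cc(=O)c6c(O)cc(O)cc6o5)cc4)c3o2)cc1 | target

**Summary**

Total step count: 12.
Longest linear sequence: 10 steps (steps 1, 2, 3, 4, 6, 7, 8, 9, 11 and 12; steps 5 and 10 are side branches).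

**Steps most likely to fail**

Step 11. The formyl group of 14 is flanked by the hydroxyl and a benzyloxy group, so metalation may be slow and the ylide may be consumed unproductively. The silver and rhodium Lewis acids may also cleave a peri benzyl ether, or the sequence may stall at the open diketone (acid treatment would then finish the dehydration). The fallback sets out from 14 and uses alkynone chemistry. Lithium (4-methoxyphenyl)acetylide (4-ethynylanisole, n-BuLi, excess, THF, −78 °C) is added to the aldehyde to give the racemic propargylic alcohol F1. MnO2 in CH2Cl2 oxidises it to the 2-hydroxyaryl ynone F2. Et2NH in EtOH then brings about conjugate addition and 6-endo ring closure with loss of the amine, which comes back to the route at 18.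

Step 7. HI formed during the oxidation may cleave the MOM acetal early, and the very electron-rich tetraoxygenated ring may then be iodinated or oxidised, or a peri benzyl ether may be lost. The fallback sets out from 10 and separates ring closure from dehydrogenation. NaOAc in refluxing EtOH isomerises the chalcone by oxa-Michael addition to the racemic flavanone F3. DDQ in refluxing dioxane then dehydrogenates C2–C3 without electrophilic iodine or acid, which comes back to the route at 11.

Step 9. The magnesium phenoxide may be sequestered by the neighbouring aryloxy and flavone oxygens, so that conversion stays low. The hydroxymethyl stage may not be oxidised, or free formaldehyde may attack the para carbon between the two benzyloxy groups. The fallback sets out from 12 and fixes the ortho position with a boron template. PhB(OH)2, (CH2O)n and catalytic EtCO2H in refluxing toluene with water removal give the benzodioxaborin F4. Exchange with propane-1,3-diol releases salicyl alcohol 13, this time isolated, and MnO2 in CH2Cl2 oxidises it, which comes back to the route at 14.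

**Further compounds**

F1 | step 11 | racemic 5,7-bis(benzyloxy)-2-(4-{4,6-bis(benzyloxy)-2-hydroxy-3-[1-hydroxy-3-(4-methoxyphenyl)prop-2-yn-1-yl]phenoxy}phenyl)-4H-chromen-4-one | COc1ccc(C#CC(O)c2c(O)c(Oc3ccc(-c4cc(=O)c5c(OCc6ccccc6)cc(OCc6ccccc6)cc5o4)cc3)c(OCc3ccccc3)cc2OCc2ccccc2)cc1
F2 | step 11 | 5,7-bis(benzyloxy)-2-(4-{4,6-bis(benzyloxy)-2-hydroxy-3-[3-(4-methoxyphenyl)prop-2-ynoyl]phenoxy}phenyl)-4H-chromen-4-one | COc1ccc(C#CC(=O)c2c(O)c(Oc3ccc(-c4cc(=O)c5c(OCc6ccccc6)cc(OCc6ccccc6)cc5o4)cc3)c(OCc3ccccc3)cc2OCc2ccccc2)cc1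
F3 | step 7 | racemic 5,7-bis(benzyloxy)-2-{4-[2,4-bis(benzyloxy)-6-(methoxymethoxy)phenoxy]phenyl}chroman-4-one | COCOc1cc(OCc2ccccc2)cc(OCc2ccccc2)c1Oc1ccc(C2CC(=O)c3c(OCc4ccccc4)cc(OCc4ccccc4)cc3O2)cc1
F4 | step 9 | 5,7-bis(benzyloxy)-2-{4-[(5,7-bis(benzyloxy)-2-phenyl-4H-1,3,2-benzodioxaborin-8-yl)oxy]phenyl}-4H-chromen-4-one | c1ccc(cc1)B1OCc2c(OCc3ccccc3)cc(OCc3ccccc3)c(Oc3ccc(-c4cc(=O)c5c(OCc6ccccc6)cc(OCc6ccccc6)cc5o4)cc3)c2O1
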